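## Retrosynthetic overview
1. The target comes from its 4'-O-methyl ether by a final aryl methyl ether cleavage. Rings B and D are bought as para-oxygenated benzenes.
2. Rings A and C form in one flask from a 6-(epoxyacylmethyl)-4-hydroxy-2-pyrone. The sequence is lactone opening, Claisen closure (ring A), then phenoxide opening of the epoxide (ring C). Inversion at the benzylic carbon gives 2R, and the retained Cα–O bond gives 3R.
3. The epoxy ketone side chain comes from acylating the pyrone C6-methyl carbanion with commercial methyl (2R,3S)-3-(4-methoxyphenyl)glycidate.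
4. The benzylic (R) centre comes from a chiral phosphoric acid catalysed 1,6-addition of C3 of triacetic acid lactone to the para-quinone methide of 4-(1-hydroxyethyl)phenol.
5. Ring order: the bought pyrone is sacrificed, then ring A and ring C form in that order in the same operation.

Assumption: the sense of induction of the phosphoric acid in step 1 cannot be predicted with certainty. The catalyst enantiomer that gives the (R) product is chosen by a test run.

## Route

Step 1
Reactants: 1 4-hydroxy-6-methyl-2H-pyran-2-one (triacetic acid lactone, 1.5 equiv); 2 (±)-4-(1-hydroxyethyl)phenol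
Product: 4 4-hydroxy-3-[(1R)-1-(4-hydroxyphenyl)ethyl]-6-methyl-2H-pyran-2-one, via para-quinone methide 3 (not isolated)
Conditions: 3,3'-bis(2,4,6-triisopropylphenyl)-1,1'-binaphthyl-2,2'-diyl hydrogen phosphate (10 mol %, the enantiomer that delivers (R)-4), 4 Å MS, ClCH2CH2Cl, 23–40 °C
Reagents that add atoms: none
Why: Proposed new method: the acid dehydrates 2 to 3 and binds the C=O of 3 through its O–H and the enol OH of 1 through its P=O, so the soft C3 of the pyrone adds 1,6 to one face of the ethylidene carbon, and rearomatisation makes the addition irreversible and sets the (R) centre; the closest known type is the chiral phosphoric acid catalysed asymmetric 1,6-conjugate addition (Friedel–Crafts type alkylation) of 1,3-dicarbonyls, naphthols and indoles to para-quinone methides made in situ from para-hydroxybenzyl alcohols.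

Step 2
Reactants: 4 4-hydroxy-3-[(1R)-1-(4-hydroxyphenyl)ethyl]-6-methyl-2H-pyran-2-one; 5 methyl (2R,3S)-3-(4-methoxyphenyl)oxirane-2-carboxylate
Product: 7 4-hydroxy-3-[(1R)-1-(4-hydroxyphenyl)ethyl]-6-{2-[(2R,3S)-3-(4-methoxyphenyl)oxiran-2-yl]-2-oxoethyl}-2H-pyran-2-one (used crude), via trilithio trianion 6 (not isolated)
Conditions: LiN(iPr)2 (3.1 equiv), THF–DMPU, −78 → −30 °C; 5 (1.0 equiv), −78 °C; AcOH, then pH 7 phosphate buffer
Reagents that add atoms: none
Why: This is a polyanion acylation (crossed Claisen condensation) in which the last-formed C6-CH2 carbanion of 6 attacks the ester carbonyl of 5 faster than the epoxide at −78 °C, the released methoxide deprotonates the new vinylogous 1,3-dicarbonyl and stops over-addition, and no stereocentre is touched because the oxirane C–H is not enolised.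

Step 3 (key step)
Reactants: 7 4-hydroxy-3-[(1R)-1-(4-hydroxyphenyl)ethyl]-6-{2-[(2R,3S)-3-(4-methoxyphenyl)oxiran-2-yl]-2-oxoethyl}-2H-pyran-2-one
Product: 10 (2R,3R)-3,5,7-trihydroxy-6-[(1R)-1-(4-hydroxyphenyl)ethyl]-2-(4-methoxyphenyl)-2,3-dihydro-4H-chromen-4-one, via triketo ester 8 (not isolated), via epoxy acylphloroglucinol 9 (not isolated)
Conditions: Mg(OMe)2 (4 equiv), MeOH–THF (degassed, Ar), 50 °C; then 1 M HCl to pH 3–4, 0 °C
Reagents that add atoms: none
Why: Proposed new method: magnesium-bound methoxide opens the enol lactone of 7 at its carbonyl to the templated triketo ester 8; the methylene next to the epoxy ketone then closes by Claisen (Dieckmann-type) attack on the ester, because the competing aldol mode would use the ester α-carbon, which carries the arylethyl group and could not aromatise, so ring A (9) forms with loss of methoxide; the phenoxide that was the pyrone ring oxygen, flanked by C–H and not held in the chelate with C=O, then opens the magnesium-activated epoxide 6-endo at the para-methoxybenzylic carbon with inversion (S becomes 2R) while the Cα–O bond stays (3R), giving the 2,3-trans, 6-substituted ring C; the closest known types are the biomimetic base or Mg(OMe)2 recyclisation of 6-(2-oxoalkyl)-4-hydroxy-2-pyrones to acylphloroglucinols and the closure of 2'-hydroxychalcone epoxides to dihydroflavonols (second half of the Algar–Flynn–Oyamada reaction).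

Step 4
Reactants: 10 (2R,3R)-3,5,7-trihydroxy-6-[(1R)-1-(4-hydroxyphenyl)ethyl]-2-(4-methoxyphenyl)-2,3-dihydro-4H-chromen-4-one
Product: 11 (2R,3R)-3,5,7-trihydroxy-2-(4-hydroxyphenyl)-6-[(1R)-1-(4-hydroxyphenyl)ethyl]-2,3-dihydro-4H-chromen-4-one (target)
Conditions: BBr3 (7 equiv), CH2Cl2, −78 → 0 °C; then ice–water
Reagents that add atoms: none
Why: In this BBr3 aryl methyl ether cleavage, boron binds the anisole oxygen and bromide removes the methyl group by SN2, while the boron chelate over 3-O, 4-C=O and 5-O deactivates ring A and the C2–O1 bond, so the three stereocentres stay intact at or below 0 °C.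

## Compound list
1 | 4-hydroxy-6-methyl-2H-pyran-2-one (triacetic acid lactone) | Cc1cc(O)cc(=O)o1 | starting material
2 | (±)-4-(1-hydroxyethyl)phenol | CC(O)c1ccc(O)cc1 | starting material
3 | 4-ethylidenecyclohexa-2,5-dien-1-one (para-quinone methide, not isolated) | CC=C1C=CC(=O)C=C1 | intermediate
4 | 4-hydroxy-3-[(1R)-1-(4-hydroxyphenyl)ethyl]-6-methyl-2H-pyran-2-one | C[C@H](c1ccc(O)cc1)c1c(O)cc(C)oc1=O | intermediate
5 | methyl (2R,3S)-3-(4-methoxyphenyl)oxirane-2-carboxylate (trans) | COC(=O)[C@@H]1O[C@H]1c1ccc(OC)cc1 | starting material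
6 | trilithium salt of 4 (phenoxide, pyronate, C6-CH2 carbanion; not isolated) | [Li+].[Li+].[Li+].C[C@H](c1ccc([O-])cc1)c1c([O-])cc([CH2-])oc1=O | intermediate
7 | 4-hydroxy-3-[(1R)-1-(4-hydroxyphenyl)ethyl]-6-{2-[(2R,3S)-3-(4-methoxyphenyl)oxiran-2-yl]-2-oxoethyl}-2H-pyran-2-one | C[C@H](c1ccc(O)cc1)c1c(O)cc(CC(=O)[C@@H]2O[C@H]2c2ccc(OC)cc2)oc1=O | intermediate
8 | methyl 2-[(1S)-1-(4-hydroxyphenyl)ethyl]-7-[(2R,3S)-3-(4-methoxyphenyl)oxiran-2-yl]-3,5,7-trioxoheptanoate (C2 epimers, present as magnesium enolate; same spatial arrangement at the benzylic carbon as in 4, the descriptor changes only through the priority rules; not isolated) | COC(=O)C([C@H](C)c1ccc(O)cc1)C(=O)CC(=O)CC(=O)[C@@H]1O[C@H]1c1ccc(OC)cc1 | intermediate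
9 | [(2R,3S)-3-(4-methoxyphenyl)oxiran-2-yl]{2,4,6-trihydroxy-3-[(1R)-1-(4-hydroxyphenyl)ethyl]phenyl}methanone (not isolated) | C[C@H](c1ccc(O)cc1)c1c(O)cc(O)c(C(=O)[C@@H]2O[C@H]2c2ccc(OC)cc2)c1O | intermediate
10 | (2R,3R)-3,5,7-trihydroxy-6-[(1R)-1-(4-hydroxyphenyl)ethyl]-2-(4-methoxyphenyl)-2,3-dihydro-4H-chromen-4-one | C[C@H](c1ccc(O)cc1)c1c(O)cc2c(c1O)C(=O)[C@H](O)[C@@H](c1ccc(OC)cc1)O2 | intermediate
11 | (2R,3R)-3,5,7-trihydroxy-2-(4-hydroxyphenyl)-6-[(1R)-1-(4-hydroxyphenyl)ethyl]-2,3-dihydro-4H-chromen-4-one | C[C@H](c1ccc(O)cc1)c1c(O)cc2c(c1O)C(=O)[C@H](O)[C@@H](c1ccc(O)cc1)O2 | target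

## Step count and risks
Total steps: 4. Longest linear sequence: 4 (1 → 4 → 7 → 10 → 11).

**Step 3 is the most likely to fail.**
- The para-methoxyphenyl epoxide may be solvolysed by methanol.
- It may be opened at Cα, giving a benzofuranone.
- Ring C may close through the hindered phenol, giving the 8-substituted isomer.
- Compound 10 is sensitive to base and air.

The fallback keeps the epoxide out of the basic stage and forms the two rings one after the other. It sets out from 5 and comes back at 10. Compound 5 with acetone and catalytic BF3·OEt2 gives methyl (4R)-5-(4-methoxyphenyl)-2,2-dimethyl-1,3-dioxolane-4-carboxylate F1. The Cα–O bond is kept, and the benzylic carbon becomes a mixture, which does not matter here. Trianion 6 is acylated with F1 as in step 2, giving 4-hydroxy-3-[(1R)-1-(4-hydroxyphenyl)ethyl]-6-{2-[(4R)-5-(4-methoxyphenyl)-2,2-dimethyl-1,3-dioxolan-4-yl]-2-oxoethyl}-2H-pyran-2-one F2. Mg(OMe)2 in refluxing MeOH, now with no labile group present, gives [(4R)-5-(4-methoxyphenyl)-2,2-dimethyl-1,3-dioxolan-4-yl]{2,4,6-trihydroxy-3-[(1R)-1-(4-hydroxyphenyl)ethyl]phenyl}methanone F3. Aqueous CF3CO2H in CH2Cl2 removes the acetonide and ionises the para-methoxybenzylic alcohol. The ortho phenol traps the cation under thermodynamic control to give 2,3-trans 10, with 3R carried over from 5.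

**Step 1 is second.**
- The methyl-substituted para-quinone methide is small, so facial selectivity may be modest.
- It can tautomerise to 4-vinylphenol and oligomerise.

The fallback sets the centre by hydride delivery instead of C–C bond formation. It sets out from 1 and comes back at 4. In(OTf)3-catalysed Markovnikov addition of 1 to 4-ethynylphenol gives 4-hydroxy-3-[1-(4-hydroxyphenyl)ethenyl]-6-methyl-2H-pyran-2-one F4. A chiral phosphoric acid with diethyl 2,6-dimethyl-1,4-dihydropyridine-3,5-dicarboxylate protonates F4 to the disubstituted para-quinone methide and delivers hydride to one face. This organocatalytic asymmetric transfer hydrogenation of hydroxy-substituted 1,1-diarylethenes gives 4.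

**Step 4 is third.**
- BBr3 and the HBr it releases may open the C2–O1 bond, causing C2 epimerisation or loss to a diketone.
- They may also cause dealkylation of ring A.

The fallback replaces the methyl ether with a benzyl ether that is removed by hydrogenolysis. It sets out from 4 (as trianion 6) and comes back at 11. Darzens condensation of 4-(benzyloxy)benzaldehyde with methyl chloroacetate (NaOMe, MeOH) gives (±)-trans-methyl 3-[4-(benzyloxy)phenyl]oxirane-2-carboxylate F5. Lipase-catalysed hydrolysis of the (2S,3R) ester, the type of kinetic resolution used to make 5, leaves methyl (2R,3S)-3-[4-(benzyloxy)phenyl]oxirane-2-carboxylate F6. Acylation of 6 with F6 gives 6-{2-[(2R,3S)-3-(4-benzyloxyphenyl)oxiran-2-yl]-2-oxoethyl}-4-hydroxy-3-[(1R)-1-(4-hydroxyphenyl)ethyl]-2H-pyran-2-one F7. The Mg(OMe)2 cascade of step 3 then gives (2R,3R)-2-(4-benzyloxyphenyl)-3,5,7-trihydroxy-6-[(1R)-1-(4-hydroxyphenyl)ethyl]-2,3-dihydro-4H-chromen-4-one F8. Finally, H2 over 10% Pd/C in EtOAc–MeOH gives 11.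

## Further compounds
F1 | step 3 | methyl (4R)-5-(4-methoxyphenyl)-2,2-dimethyl-1,3-dioxolane-4-carboxylate (C5 epimers) | COC(=O)[C@@H]1OC(C)(C)OC1c1ccc(OC)cc1
F2 | step 3 | 4-hydroxy-3-[(1R)-1-(4-hydroxyphenyl)ethyl]-6-{2-[(4R)-5-(4-methoxyphenyl)-2,2-dimethyl-1,3-dioxolan-4-yl]-2-oxoethyl}-2H-pyran-2-one | C[C@H](c1ccc(O)cc1)c1c(O)cc(CC(=O)[C@@H]2OC(C)(C)OC2c2ccc(OC)cc2)oc1=O
F3 | step 3 | [(4R)-5-(4-methoxyphenyl)-2,2-dimethyl-1,3-dioxolan-4-yl]{2,4,6-trihydroxy-3-[(1R)-1-(4-hydroxyphenyl)ethyl]phenyl}methanone | C[C@H](c1ccc(O)cc1)c1c(O)cc(O)c(C(=O)[C@@H]2OC(C)(C)OC2c2ccc(OC)cc2)c1O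
F4 | step 1 | 4-hydroxy-3-[1-(4-hydroxyphenyl)ethenyl]-6-methyl-2H-pyran-2-one | C=C(c1ccc(O)cc1)c1c(O)cc(C)oc1=O
F5 | step 4 | (±)-trans-methyl 3-[4-(benzyloxy)phenyl]oxirane-2-carboxylate (racemate) | COC(=O)C1OC1c1ccc(OCc2ccccc2)cc1
F6 | step 4 | methyl (2R,3S)-3-[4-(benzyloxy)phenyl]oxirane-2-carboxylate | COC(=O)[C@@H]1O[C@H]1c1ccc(OCc2ccccc2)cc1
F7 | step 4 | 6-{2-[(2R,3S)-3-(4-benzyloxyphenyl)oxiran-2-yl]-2-oxoethyl}-4-hydroxy-3-[(1R)-1-(4-hydroxyphenyl)ethyl]-2H-pyran-2-one | C[C@H](c1ccc(O)cc1)c1c(O)cc(CC(=O)[C@@H]2O[C@H]2c2ccc(OCc3ccccc3)cc2)oc1=O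
F8 | step 4 | (2R,3R)-2-(4-benzyloxyphenyl)-3,5,7-trihydroxy-6-[(1R)-1-(4-hydroxyphenyl)ethyl]-2,3-dihydro-4H-chromen-4-one | C[C@H](c1ccc(O)cc1)c1c(O)cc2c(c1O)C(=O)[C@H](O)[C@@H](c1ccc(OCc3ccccc3)cc1)O2
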